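All runs stem from a simulated flask from invented constants; the scatter is artificial.

Amounts first: dawn and midnight each charge 0.30 M of first end groups, against 0.660 M and 0.330 M of second end groups. You need to know how the first end groups split between links and a side loss.

| flask | first end groups | second end groups | remark | time |
|---|---|---|---|---|
| south | 0.45 M | 0.33 M | run made earlier |  |
| east | 0.15 M | 0.33 M | run made earlier |  |
| dawn | 0.30 M | 0.660 M |  | 40 h |
| midnight | 0.30 M | 0.330 M |  | 40 h |

- south (time / h: links / %, first end groups / %): 2.00: 61.4, 21.9; 3.00: 66.5, 16.3; 5.00: 70.0, 11.3; 8.00: 71.0, 9.0; 15.0: 72.9, 6.2; 25.0: 73.1, 4.2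
- east (time / h: links / %, first end groups / %): 4.00: 94.7, 0.8; 8.00: 96.8, 1.0; 12.0: 95.2, 0; 15.0: 94.9, 0.6; 20.0: 94.5, 0.5; 25.0: 96.1, 0.5

(scatter of a reading: 0.5 percentage points)

* which of these there is most of at the end, counted by the first end groups in it, dawn (first end groups / links)
* which of these there is most of at the end, counted by the first end groups in it, midnight (first end groups / links)
* how much there is at the end of the one of these that leads, in percent of the first end groups charged: dawn
* how much there is at the end of the one of these that leads, in percent of the first end groups charged: midnight

- the numbers in the tables scatter by 0.5 percentage points (one standard deviation)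
- a reading or a percentage of links counts all its forms, free or not

In south, links stop near 73.1 %, while first end groups still fall from 9.0 % to 4.2 % between 8.00 h and 25.0 h, so they have a second exit. My reckoning takes links as first order in each end group and the loss as second order in first end groups. Write [A] and [B] for the free end groups, a and b for their charges. In east, links average 95.4 %. The loss is small there, so [A] follows [B] − (b − a), and integrating gives:

r = (lost first end groups, in M) / (a − (b − a) ln(b/(b − a))) = 0.170

This r, first end groups lost per link made divided by [A]/[B], is the selectivity factor. Now draw [A] against [B]. The slope is 1 + r[A]/[B], which starts at 1.15 in midnight and 1.08 in dawn. With s = 1 − r = 0.830, the curve meets [A] = 0 where the free share of second end groups is: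

f = (1 − s·a/b)^(1/s)

Dawn gives f = 56.5 % and links of 95.7 %. Midnight gives f = 18.4 % and links of 89.8 %. In south, s·a/b is 1.13, above 1, so the bracket is negative, the curve meets [B] = 0 first and links level at b/a, 73.3 %, against the 73.1 % read last. East reads flat from 4.00 h. I take midnight's tail in [A] as pseudo-first-order in [B].

Stretching east's time by the ratio of end [B] gives 12.3 h for midnight, less than 40 h.

The forecast says links lead in dawn at 95.4 % and links in midnight at 89.5 %, on the ground that “selectivity depends only on the concentration ratio”. My figures, 95.7 % and 89.8 %, stand 0.30 percentage points and 0.30 points from its two.

Dawn gives links at 95.7 %, and midnight gives links at 89.8 %.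

    first end groups + second end groups → links (k = 0.00144 M⁻¹ s⁻¹)
    crystals ⇌ links, rate k2*(cs2 - [links]) while solid is left; crystals form when [links] > cs2 (solubility = 0.220 M, k = 5.66 × 10⁻⁴ s⁻¹)
    2 first end groups → self-condensation product (k = 1.21 × 10⁻⁴ M⁻¹ s⁻¹)

Midnight keeps 18.3 % of its second end groups free, against f of 18.4 %. A neighbour of dawn charged with 1.2 M of first end groups has b/a of 0.550, below s, so the bracket is negative and the reckoning gives links of 55.0 %. That flask ends with second end groups at 0 % and links at 55.0 %.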